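## Retrosynthetic overview
1. Exchange the C12 acetate for a silyl ether. Then open the C10=C11 alkene by aldol/dehydration into a C1–C10 aldehyde and an α-unsubstituted β-silyloxy-γ-isobutenyl butyrolactone.
2. The C1–C10 aldehyde comes from an aliphatic Claisen [3,3] rearrangement, which makes C8–C9, sets 6E and delivers the CHO. Its substrate is the vinyl ether of an isopropenyl carbinol, made by a singlet-oxygen ene reaction on neryl methacrylate, which comes from nerol (2Z bought).
3. The lactone comes from Wittig isopropylidenation of the C5 aldehyde of 2-deoxy-D-ribono-1,4-lactone, which comes from 2-deoxy-D-ribose (its C3 and C4 are C12 and C13).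
4. Ring order: the only ring, the γ-lactone, is closed first in its branch by lactol oxidation and is never reopened.

Assumption: the SMILES reads as 2Z, 6E, 10E (chain anti to the lactone C=O), C12 = S and C13 = R, with OAc and isobutenyl trans. Locants follow the geranylgeraniol skeleton, C1 being the OCH2 of the methacrylate. A one-flask sequence counts as one step.

## Route

**Step 1**
Reactants: 1 nerol; 2 methacryloyl chloride
Product: 3 neryl methacrylate [(2Z)-3,7-dimethylocta-2,6-dien-1-yl 2-methylprop-2-enoate]
Conditions: Et3N, DMAP (cat.), CH2Cl2, 0 °C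
Reagents that add atoms: methacryloyl chloride C=C(C)C(=O)Cl
Why: DMAP-catalysed O-acylation under basic conditions leaves the bought 2Z alkene untouched and installs the final C1 ester at once, so this branch needs no protecting group.

**Step 2**
Reactants: 3 neryl methacrylate
Product: 5 (2Z)-6-hydroxy-3,7-dimethylocta-2,7-dien-1-yl methacrylate (racemic at C6), via allylic hydroperoxide 4 (not isolated)
Conditions: O2, TPP (cat.), hν, CH2Cl2, 0 °C; then PPh3, 0 °C → rt
Reagents that add atoms: dioxygen O=O
Why: The Schenck ene reaction of singlet oxygen attacks only the electron-rich 6,7-alkene and PPh3 reduces the hydroperoxide; the secondary (wanted) and tertiary alcohols form about 1:1 and are separated, and the racemic C6 centre is erased in step 3.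

**Step 3 (key step)**
Reactants: 5 allylic alcohol; 6 n-butyl vinyl ether
Product: 8 (2Z,6E)-3,7-dimethyl-10-oxodeca-2,6-dien-1-yl methacrylate, via allyl vinyl ether 7 (not isolated)
Conditions: n-BuOCH=CH2 (solvent), Hg(OAc)2 (10 mol %), NaOAc, BHT, sealed tube, 95 → 125 °C
Reagents that add atoms: n-butyl vinyl ether C=COCCCC
Why: Hg(II)-catalysed transvinylation followed by Claisen [3,3]-sigmatropic rearrangement through a chair with the C5 chain equatorial makes the C8–C9 bond, the 6E alkene (about 9:1, minor 6Z removed on AgNO3–silica) and the aldehyde in one operation.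

**Step 4**
Reactants: 9 2-deoxy-D-ribose
Product: 10 2-deoxy-D-ribono-1,4-lactone [(4S,5R)-4-hydroxy-5-(hydroxymethyl)oxolan-2-one]
Conditions: Br2, NaHCO3, H2O, 0–5 °C; evaporate, take up in EtOH/acetone, filter
Reagents that add atoms: none
Why: Bromine-water oxidation of the lactol gives the stable five-membered lactone without touching sugar C3 and C4, which are C12 (S) and C13 (R) of the target with the trans relationship already in place.

**Step 5**
Reactants: 10 2-deoxy-D-ribono-1,4-lactone
Product: 11 (4S,5R)-4-(triethylsilyloxy)-5-[(triethylsilyloxy)methyl]oxolan-2-one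
Conditions: Et3SiCl (2.4 equiv), imidazole, DMF, 0 °C → rt
Reagents that add atoms: chlorotriethylsilane CC[Si](Cl)(CC)CC
Why: Imidazole-promoted silylation of both hydroxyls masks C12–OH for the enolate chemistry and prepares the primary position for direct oxidation.

**Step 6**
Reactants: 11 bis-TES lactone
Product: 13 (2S,3S)-5-oxo-3-(triethylsilyloxy)oxolane-2-carbaldehyde, via alkoxysulfonium chloride 12 (not isolated)
Conditions: (COCl)2, DMSO, CH2Cl2, −78 → −40 °C; Et3N, −78 → 0 °C; used crude
Reagents that add atoms: none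
Why: Under Swern conditions activated DMSO displaces only the unhindered primary TES ether and oxidises it to the aldehyde, while the secondary TES ether survives and cold work-up avoids epimerisation or β-elimination.

**Step 7**
Reactants: 13 lactone aldehyde; 14 isopropyltriphenylphosphonium iodide
Product: 16 (4S,5R)-5-(2-methylprop-1-en-1-yl)-4-(triethylsilyloxy)oxolan-2-one, via isopropylidenetriphenylphosphorane 15 (not isolated)
Conditions: 14, n-BuLi, THF, 0 °C; then 13, −78 → 0 °C
Reagents that add atoms: isopropyltriphenylphosphonium iodide CC(C)[P+](c1ccccc1)(c1ccccc1)c1ccccc1.[I-]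
Why: Wittig olefination by the non-stabilised ylide takes the aldehyde at −78 °C much faster than the lactone carbonyl or the α-proton, so the isobutenyl group is installed with C13 intact and without any E/Z question.

**Step 8**
Reactants: 16 lactone; 8 aldehyde
Product: 18 (2Z,6E)-10-hydroxy-3,7-dimethyl-10-[(4S,5R)-5-(2-methylprop-1-enyl)-2-oxo-4-(triethylsilyloxy)oxolan-3-yl]deca-2,6-dien-1-yl methacrylate (C10 epimers; C11 mainly trans to OSiEt3), via lithium enolate 17 (not isolated)
Conditions: LiHMDS (1.05 equiv), THF, −78 °C; 8, −78 °C, 30 min; AcOH/THF quench at −78 °C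
Reagents that add atoms: none
Why: In this lithium-enolate aldol addition the aldehyde reacts at −78 °C far faster than the methacrylate, and the cold quench prevents β-elimination and silyl migration; the new C10 and C11 centres need no control because step 9 removes them.

**Step 9**
Reactants: 18 aldol
Product: 20 (2Z,6E)-3,7-dimethyl-10-[(3E,4S,5R)-5-(2-methylprop-1-enyl)-2-oxo-4-(triethylsilyloxy)oxolan-3-ylidene]deca-2,6-dien-1-yl methacrylate, via mesylate 19 (not isolated)
Conditions: MsCl, Et3N, CH2Cl2, −20 → 0 °C; then DBU, 0 °C → rt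
Reagents that add atoms: none
Why: Mesylation followed by DBU-induced E1cB elimination expels the far better leaving group (OMs rather than OSiEt3) and converges both C10 epimers on the more stable E-alkylidene lactone, any Z isomer being removed on silica.

**Step 10**
Reactants: 20 TES-protected alkylidene lactone; 21 acetic anhydride
Product: 23 target CNP0152230.1, via free C12 alcohol 22 (not isolated)
Conditions: HF·pyridine, pyridine–THF, 0 °C → rt (PTFE flask); then Ac2O (excess), DMAP (5 mol %), 0 °C
Reagents that add atoms: acetic anhydride CC(=O)OC(C)=O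
Why: Fluoride-driven Si–O cleavage and O-acetylation in the same flask never break the C12–O bond, so configuration is retained, and the buffered conditions spare the allylic C13–O and C1–O bonds and the 2Z alkene.

## Compound list
1 | nerol | OC/C=C(/C)CCC=C(C)C | starting material
2 | methacryloyl chloride | C=C(C)C(=O)Cl | starting material
3 | neryl methacrylate | C=C(C)C(=O)OC/C=C(/C)CCC=C(C)C | intermediate
4 | (2Z)-6-hydroperoxy-3,7-dimethylocta-2,7-dien-1-yl methacrylate (racemic) | C=C(C)C(=O)OC/C=C(/C)CCC(OO)C(C)=C | intermediate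
5 | (2Z)-6-hydroxy-3,7-dimethylocta-2,7-dien-1-yl methacrylate (racemic) | C=C(C)C(=O)OC/C=C(/C)CCC(O)C(C)=C | intermediate
6 | n-butyl vinyl ether | C=COCCCC | starting material
7 | (2Z)-6-(ethenyloxy)-3,7-dimethylocta-2,7-dien-1-yl methacrylate | C=C(C)C(=O)OC/C=C(/C)CCC(OC=C)C(C)=C | intermediate
8 | (2Z,6E)-3,7-dimethyl-10-oxodeca-2,6-dien-1-yl methacrylate | C=C(C)C(=O)OC/C=C(/C)CC/C=C(\C)CCC=O | intermediate
9 | 2-deoxy-D-ribose (drawn open-chain) | O=CC[C@H](O)[C@H](O)CO | starting material
10 | 2-deoxy-D-ribono-1,4-lactone | O=C1C[C@H](O)[C@@H](CO)O1 | intermediate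
11 | 3,5-bis-O-triethylsilyl-2-deoxy-D-ribono-1,4-lactone | O=C1C[C@H](O[Si](CC)(CC)CC)[C@@H](CO[Si](CC)(CC)CC)O1 | intermediate
12 | {[(2R,3S)-5-oxo-3-(triethylsilyloxy)oxolan-2-yl]methoxy}dimethylsulfonium chloride | O=C1C[C@H](O[Si](CC)(CC)CC)[C@@H](CO[S+](C)C)O1.[Cl-] | intermediate
13 | (2S,3S)-5-oxo-3-(triethylsilyloxy)oxolane-2-carbaldehyde | O=C1C[C@H](O[Si](CC)(CC)CC)[C@@H](C=O)O1 | intermediate
14 | isopropyltriphenylphosphonium iodide | CC(C)[P+](c1ccccc1)(c1ccccc1)c1ccccc1.[I-] | starting material
15 | isopropylidenetriphenylphosphorane | CC(C)=P(c1ccccc1)(c1ccccc1)c1ccccc1 | intermediate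
16 | (4S,5R)-5-(2-methylprop-1-en-1-yl)-4-(triethylsilyloxy)oxolan-2-one | O=C1C[C@H](O[Si](CC)(CC)CC)[C@@H](C=C(C)C)O1 | intermediate
17 | lithium enolate of 16 | [Li+].[O-]C1=C[C@H](O[Si](CC)(CC)CC)[C@@H](C=C(C)C)O1 | intermediate
18 | aldol adduct (C10/C11 mixture) | C=C(C)C(=O)OC/C=C(/C)CC/C=C(\C)CCC(O)C1C(=O)O[C@H](C=C(C)C)[C@H]1O[Si](CC)(CC)CC | intermediate
19 | C10 mesylate of 18 | C=C(C)C(=O)OC/C=C(/C)CC/C=C(\C)CCC(OS(C)(=O)=O)C1C(=O)O[C@H](C=C(C)C)[C@H]1O[Si](CC)(CC)CC | intermediate
20 | (E)-alkylidene lactone, C12 TES ether | C=C(C)C(=O)OC/C=C(/C)CC/C=C(\C)CC/C=C1/C(=O)O[C@H](C=C(C)C)[C@H]1O[Si](CC)(CC)CC | intermediate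
21 | acetic anhydride | CC(=O)OC(C)=O | starting material
22 | (E)-alkylidene lactone, free C12 alcohol | C=C(C)C(=O)OC/C=C(/C)CC/C=C(\C)CC/C=C1/C(=O)O[C@H](C=C(C)C)[C@H]1O | intermediate
23 | (2Z,6E)-10-[(3E,4S,5R)-4-acetoxy-5-(2-methylprop-1-enyl)-2-oxooxolan-3-ylidene]-3,7-dimethyldeca-2,6-dien-1-yl methacrylate | C=C(C)C(=O)OC/C=C(/C)CC/C=C(\C)CC/C=C1/C(=O)O[C@H](C=C(C)C)[C@H]1OC(C)=O | target

## Count and risks
Total step count: 10 (chain branch 3, lactone branch 4, joint end 3).
Longest linear sequence: 7 steps (9 → 23, steps 4–10).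

**Risk 1, step 2.**
- Failure mode: the ene reaction cannot deliver more than about half of the material as 5, and the two allylic alcohols may be hard to separate.
- Span: the fallback sets out from 3 and comes back at 5.
- Epoxidation: mCPBA (1 equiv, NaHCO3, CH2Cl2, 0 °C) epoxidises only the electron-rich 6,7-alkene to 6,7-epoxyneryl methacrylate F1.
- Isomerisation: TMSOTf/2,6-lutidine followed by DBU (toluene, −78 °C → rt) opens the epoxide at its tertiary carbon and removes a methyl proton. This gives the allyl trimethylsilyl ether F2 as a single regioisomer.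
- Return: citric acid in MeOH frees 5.

**Risk 2, step 3.**
- Failure mode: with only H on the oxygen-bearing vinyl carbon, the chair with an axial chain is weakly penalised. The 6Z content may therefore reach 10–15 %, and the methacrylate may oligomerise at 125 °C.
- Span: the fallback sets out from 5 and comes back at 8.
- Rearrangement: Eschenmoser–Claisen rearrangement with N,N-dimethylacetamide dimethyl acetal (toluene, 110 °C, BHT) gives the dimethylamide F3. The NMe2 group clashes 1,3-diaxially with an axial chain, so E is at least 98:2.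
- Return: Cp2Zr(H)Cl (THF, rt, minutes) reduces the tertiary amide to aldehyde 8 and leaves the ester alone.

**Risk 3, step 8.**
- Failure mode: enolate 17 may expel triethylsilanolate (E1cB to the butenolide) or simply deprotonate the enolisable aldehyde.
- Span: the fallback sets out from 16 and comes back at 18.
- Soft enolisation: TMSOTf/Et3N (Et2O, 0 °C) gives the neutral silyl ketene acetal F4, which has no anionic drive to eliminate.
- Return: Mukaiyama aldol addition of F4 to 8 (BF3·OEt2, CH2Cl2, −78 °C) gives 18 after work-up.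

## Further compounds
F1 | step 2 | 6,7-epoxyneryl methacrylate (racemic) | C=C(C)C(=O)OC/C=C(/C)CCC1OC1(C)C
F2 | step 2 | (2Z)-3,7-dimethyl-6-(trimethylsilyloxy)octa-2,7-dien-1-yl methacrylate | C=C(C)C(=O)OC/C=C(/C)CCC(O[Si](C)(C)C)C(C)=C
F3 | step 3 | (2Z,6E)-10-(dimethylamino)-3,7-dimethyl-10-oxodeca-2,6-dien-1-yl methacrylate | C=C(C)C(=O)OC/C=C(/C)CC/C=C(\C)CCC(=O)N(C)C
F4 | step 8 | (4S,5R)-5-(2-methylprop-1-enyl)-4-(triethylsilyloxy)-2-(trimethylsilyloxy)-4,5-dihydrofuran | C[Si](C)(C)OC1=C[C@H](O[Si](CC)(CC)CC)[C@@H](C=C(C)C)O1
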